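Labels: each alkaloid half is numbered as a cyclopenta[c]pyridine (C1, N2, C3, C4, C4a, C5, C6, C7, C7a).
Cuts: first the two C6–O ester bonds, giving two identical amino alcohols and (2E,6E)-2,6-dimethylocta-2,6-dienedioic acid. Then C5–C6 of the cyclopentane, then C4a=C5, C7a–C7 and C4–CH3 on a purchased piperidine ring.
Enabling feature: in the five-membered ring C5 is bonded only to C4a and C6, and C6 reaches C4a the other way round through C7 and C7a. Opening C5–C6 therefore leaves a formyl group (C6) and a methylene group (C4a=C5) on the intact piperidine ring, which together form a 2,3,4-substituted pent-4-enal.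
Forward order: the six-membered ring is decorated (C4 methyl, C7a isopropenyl, oxygen at C4a). A temporary γ-lactone sorts out C6 and C7, C4a is methylenated, and the cyclopentanone closes last. The C10 diacid then joins two halves.
Stereochemistry: C4 comes from an asymmetric conjugate addition, C7a from hydroboration anti to the C4 methyl, and C7 from equilibration of the trans-fused lactone. C4a comes from the ring closure, C6 from convex-face hydride delivery followed by Mitsunobu inversion, and both E alkenes from geranyl acetate.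
Key step: step 10

Assumption: the aza-enone is taken to show the same facial sense as cyclohex-2-enone with the copper–phosphoramidite catalyst, and (S)-BINAP is taken as the antipode that reinforces the substrate bias in the ring closure; if either sense proves opposite, the mirror-image ligand is used and nothing else changes.

Step 1
Reactants: 1 tert-butyl 3-oxo-3,6-dihydropyridine-1(2H)-carboxylate
Product: 3 tert-butyl (3R)-3-methyl-5-(trifluoromethylsulfonyloxy)-3,6-dihydropyridine-1(2H)-carboxylate, via methylzinc enolate 2 (not isolated)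
Conditions: Me2Zn (1.5 equiv), Cu(OTf)2 (2 mol %), (S,R,R)-BINOL bis(1-phenylethyl)amine phosphoramidite (4 mol %), toluene, −30 °C; then Tf2O (1.3 equiv), −30 to 0 °C
Reagents that add atoms: dimethylzinc, C[Zn]C; trifluoromethanesulfonic anhydride, O=S(=O)(OS(=O)(=O)C(F)(F)F)C(F)(F)F
Why: Copper-catalysed enantioselective conjugate addition of a dialkylzinc works best on six-membered cyclic enones, the chiral phosphoramidite–copper complex chooses the enone face and so sets C4 (R), and O-triflation of the regiodefined zinc enolate fixes the double bond between C7a and C4a, where C4 can no longer epimerise.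

Step 2
Reactants: 3 tert-butyl (3R)-3-methyl-5-(trifluoromethylsulfonyloxy)-3,6-dihydropyridine-1(2H)-carboxylate; 4 4,4,5,5-tetramethyl-2-(prop-1-en-2-yl)-1,3,2-dioxaborolane
Product: 5 tert-butyl (3R)-3-methyl-5-(prop-1-en-2-yl)-3,6-dihydropyridine-1(2H)-carboxylate
Conditions: Pd(dppf)Cl2 (3 mol %), K2CO3, 1,4-dioxane/H2O, 60 °C
Reagents that add atoms: none
Why: Suzuki–Miyaura coupling of an enol triflate with an alkenylboronate is routine, brings in C7, its methyl group and C6 in one piece, creates no stereocentre and leaves allylic C4 untouched.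

Step 3
Reactants: 5 tert-butyl (3R)-3-methyl-5-(prop-1-en-2-yl)-3,6-dihydropyridine-1(2H)-carboxylate
Product: 8 tert-butyl (3R,4R,5S)-4-hydroxy-3-(1-hydroxypropan-2-yl)-5-methylpiperidine-1-carboxylate (C7 epimers), via C6 9-BBN adduct 6 (not isolated), via C6/C4a bis-borane 7 (not isolated)
Conditions: 9-BBN (1.1 equiv), THF, 0 °C to rt; BH3·THF (1.5 equiv), 0 °C to rt; NaOH, H2O2, 0 °C
Reagents that add atoms: hydrogen peroxide, OO
Why: In this hydroboration–oxidation 9-BBN takes only the unhindered 1,1-disubstituted alkene (boron on C6, C7 formed without control), and BH3 then adds syn to the trisubstituted ring alkene with boron on C4a and hydrogen on C7a from the face away from the C4 methyl, which can stand pseudoaxial at little cost in the flattened N-acyl tetrahydropyridine, so that retentive oxidation leaves the C7a side chain cis to the C4 methyl and the C4a hydroxyl trans to both.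

Step 4
Reactants: 8 tert-butyl (3R,4R,5S)-4-hydroxy-3-(1-hydroxypropan-2-yl)-5-methylpiperidine-1-carboxylate (C7 epimers)
Product: 10 trans-fused γ-lactone tert-butyl 3,7-dimethyl-2-oxooctahydrofuro[3,2-c]pyridine-5-carboxylate (C7 epimers), via bicyclic lactol 9 (not isolated)
Conditions: TEMPO (10 mol %), PhI(OAc)2 (2.5 equiv), CH2Cl2, rt
Reagents that add atoms: none
Why: In this oxidative lactonisation of a 1,4-diol, TEMPO/PhI(OAc)2 oxidises the primary alcohol selectively, the aldehyde is caught by the neighbouring equatorial C4a hydroxyl as lactol 9 and oxidised on to the lactone, which tells the two oxygens apart without a protecting group and creates no lasting stereocentre.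

Step 5
Reactants: 10 trans-fused γ-lactone (C7 epimers)
Product: 11 trans-fused γ-lactone with the C7 methyl cis to H-7a (single C7 epimer)
Conditions: KOt-Bu (20 mol %), THF/t-BuOH, 0 °C to rt; AcOH quench
Reagents that add atoms: none
Why: In this enolate equilibration of an α-methyl-γ-lactone the epimer with the C7 methyl beside C1 is nearly eclipsed in the rigid trans-fused bicycle, so the mixture should drain to the epimer with the methyl cis to H-7a, which is the C7 (S) configuration of the target, while C4, C4a and C7a carry no acidic hydrogen.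

Step 6
Reactants: 11 trans-fused γ-lactone (single C7 epimer)
Product: 12 tert-butyl (3R,4R,5S)-4-hydroxy-3-[(2S)-1-(methoxy(methyl)amino)-1-oxopropan-2-yl]-5-methylpiperidine-1-carboxylate
Conditions: MeNH(OMe)·HCl (3 equiv), i-PrMgCl (6 equiv), THF, −20 to 0 °C
Reagents that add atoms: N,O-dimethylhydroxylamine hydrochloride, CNOC.Cl
Why: Aminolysis of a lactone with the magnesium amide of N,O-dimethylhydroxylamine (Weinreb amide formation) should be fast for the strained trans-fused ring, frees the C4a hydroxyl, stores C6 at a level that a hydride takes only to the aldehyde, and changes no stereocentre.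

Step 7
Reactants: 12 hydroxy N-methoxy-N-methylamide
Product: 13 tert-butyl (3R,5S)-3-[(2S)-1-(methoxy(methyl)amino)-1-oxopropan-2-yl]-5-methyl-4-oxopiperidine-1-carboxylate
Conditions: Dess–Martin periodinane, CH2Cl2, 0 °C to rt
Reagents that add atoms: none
Why: Dess–Martin oxidation is fast and nearly neutral, so the hydroxy amide is oxidised before it can relactonise, and the 3,5-cis diequatorial ketone formed is also the thermodynamic isomer, so C4 and C7a have no drive to epimerise.

Step 8
Reactants: 13 keto N-methoxy-N-methylamide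
Product: 14 tert-butyl (3R,5S)-3-methyl-4-methylidene-5-[(2S)-1-(methoxy(methyl)amino)-1-oxopropan-2-yl]piperidine-1-carboxylate
Conditions: Cp2TiMe2 (2 equiv), toluene, 70 °C, dark
Reagents that add atoms: dimethyltitanocene, C[Ti](C)(C1C=CC=C1)C1C=CC=C1
Why: In the Petasis methylenation the non-basic titanium methylidene olefinates hindered, enolisable ketones without epimerisation and attacks a ketone well before an amide or carbamate carbonyl, which installs C5 and removes the acidity of H-4 and H-7a for good.

Step 9
Reactants: 14 methylidene N-methoxy-N-methylamide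
Product: 15 tert-butyl (3R,5S)-3-methyl-4-methylidene-5-[(2S)-1-oxopropan-2-yl]piperidine-1-carboxylate
Conditions: i-Bu2AlH (1.3 equiv), THF, −78 °C; aq Rochelle salt
Reagents that add atoms: none
Why: Hydride reduction of an N-methoxy-N-methylamide stops at the chelated tetrahedral aluminate, which releases the aldehyde only on work-up (Weinreb aldehyde synthesis), so neither over-reduction nor C7 epimerisation is expected and the Boc group and the alkene are inert at −78 °C.

Step 10
Reactants: 15 tert-butyl (3R,5S)-3-methyl-4-methylidene-5-[(2S)-1-oxopropan-2-yl]piperidine-1-carboxylate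
Product: 16 tert-butyl (4R,4aS,7S,7aR)-4,7-dimethyl-6-oxooctahydro-2H-cyclopenta[c]pyridine-2-carboxylate
Conditions: [Rh(nbd)((S)-BINAP)]BF4 (5 mol %), activated with H2 then purged with Ar, CH2Cl2, 25 to 40 °C
Reagents that add atoms: none
Why: The cationic catalyst, rhodium in its monovalent state, opens the cycle by oxidative addition of the aldehyde C6–H bond; the trivalent acyl(hydrido)rhodium species binds the C4a=C5 double bond, passes its hydride to C4a and keeps C5 as a primary alkyl ligand, and C5–C6 then forms by reductive elimination from this six-membered metallacycle, which regenerates the catalyst. The closest known reaction type is the cyclisation of 4-substituted and 3,4-disubstituted pent-4-enals to cyclopentanones with cationic rhodium diphosphine complexes, for which BINAP is the standard chiral ligand. The cyclopentanone closes in a formally 5-endo-trig mode, which is open here because the bond is made inside the metallacycle and not by direct attack on the alkene. The one new stereocentre, C4a, is controlled by the substrate and reinforced by the ligand: with the side chain equatorial on C7a and the C7 methyl anti to C4a, the acyl–rhodium unit fits best into the pocket between C4a and the axial H-7a, under the alkene face opposite to the C4 methyl and C7, so hydrogen arrives there, C5 swings axial and the fusion becomes cis (4aS), a closure that is also less strained than the trans-fused one. The step needs cyclisation to outrun decarbonylation and hydride-induced migration of the alkene into the ring; the 1,1-disubstituted alkene steers the hydride to C4a and avoids a tertiary alkyl–rhodium bond, the chelating diphosphine on a cationic centre leaves no site for carbonyl extrusion, and the carbamate keeps nitrogen off the metal.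

Step 11
Reactants: 16 tert-butyl (4R,4aS,7S,7aR)-4,7-dimethyl-6-oxooctahydro-2H-cyclopenta[c]pyridine-2-carboxylate
Product: 18 (4R,4aS,6S,7S,7aR)-2,4,7-trimethyloctahydro-1H-cyclopenta[c]pyridin-6-ol, via N-Boc 6S alcohol 17 (not isolated)
Conditions: LiAlH4 (5 equiv), THF, −78 °C, then reflux
Reagents that add atoms: none
Why: At low temperature the small aluminohydride should attack the C6 ketone from the convex face of the cis-fused bicycle (the face of H-4a and H-7a), placing the hydroxyl on the concave face trans to the C7 methyl (6S), and at reflux the same reagent carries out the standard reduction of the tert-butyl carbamate to the N-methyl group.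

Step 12
Reactants: 19 geranyl acetate
Product: 20 (2E,6E)-8-hydroxy-3,7-dimethylocta-2,6-dien-1-yl acetate
Conditions: SeO2 (10 mol %), t-BuOOH (2 equiv), salicylic acid (10 mol %), CH2Cl2, rt
Reagents that add atoms: tert-butyl hydroperoxide, CC(C)(C)OO (oxygen atom passed on through selenium dioxide, O=[Se]=O)
Why: The Riley allylic oxidation runs by ene reaction and [2,3]-shift and attacks the more electron-rich terminal trisubstituted alkene at its E methyl group only, so the 6E geometry is fixed and the acetate-deactivated 2,3-alkene is left alone.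

Step 13
Reactants: 20 (2E,6E)-8-hydroxy-3,7-dimethylocta-2,6-dien-1-yl acetate
Product: 21 (2E,6E)-2,6-dimethylocta-2,6-diene-1,8-diol
Conditions: K2CO3 (20 mol %), MeOH, rt
Reagents that add atoms: none
Why: Carbonate-catalysed transesterification with methanol removes the acetate without touching either alkene.

Step 14
Reactants: 21 (2E,6E)-2,6-dimethylocta-2,6-diene-1,8-diol
Product: 22 (2E,6E)-2,6-dimethylocta-2,6-dienedial
Conditions: MnO2 (excess), CH2Cl2, rt
Reagents that add atoms: none
Why: MnO2 oxidises allylic alcohols selectively to enals under neutral conditions, so both termini reach the aldehyde level with the E geometries kept.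

Step 15
Reactants: 22 (2E,6E)-2,6-dimethylocta-2,6-dienedial
Product: 23 (2E,6E)-2,6-dimethylocta-2,6-dienedioic acid
Conditions: NaClO2, NaH2PO4, 2-methylbut-2-ene, t-BuOH/H2O, 0 °C to rt
Reagents that add atoms: sodium chlorite, [Na+].[O-]Cl=O
Why: The Pinnick oxidation converts enals into enoic acids without alkene isomerisation because 2-methylbut-2-ene scavenges the hypochlorous acid that is formed.

Step 16
Reactants: 18 (4R,4aS,6S,7S,7aR)-2,4,7-trimethyloctahydro-1H-cyclopenta[c]pyridin-6-ol (2.2 equiv); 23 (2E,6E)-2,6-dimethylocta-2,6-dienedioic acid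
Product: 26 bis[(4R,4aS,6R,7S,7aR)-2,4,7-trimethyloctahydro-1H-cyclopenta[c]pyridin-6-yl] (2E,6E)-2,6-dimethylocta-2,6-dienedioate (CNP0240822.3), via C1 monoester 24 (not isolated), via C8 monoester 25 (not isolated)
Conditions: PPh3 (3 equiv), DIAD (3 equiv), THF, 0 °C to rt
Reagents that add atoms: none
Why: In the double Mitsunobu esterification each C6 alkoxyphosphonium ion is displaced by a carboxylate of 23 from the open convex face with SN2 inversion (6S to 6R), the tertiary amines are tolerated, and the E enoates stay intact because the acid is never activated at its carbonyl group.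

Compound list
1 | tert-butyl 3-oxo-3,6-dihydropyridine-1(2H)-carboxylate (carbonyl carbon = future C7a) | O=C1C=CCN(C(=O)OC(C)(C)C)C1 | starting material
2 | methylzinc enolate of tert-butyl (5R)-5-methyl-3-oxopiperidine-1-carboxylate (C7a–O–ZnMe, C7a=C4a) | C[C@H]1CN(C(=O)OC(C)(C)C)CC(O[Zn]C)=C1 | intermediate
3 | tert-butyl (3R)-3-methyl-5-(trifluoromethylsulfonyloxy)-3,6-dihydropyridine-1(2H)-carboxylate | C[C@H]1CN(C(=O)OC(C)(C)C)CC(OS(=O)(=O)C(F)(F)F)=C1 | intermediate
4 | 4,4,5,5-tetramethyl-2-(prop-1-en-2-yl)-1,3,2-dioxaborolane | CC(=C)B1OC(C)(C)C(C)(C)O1 | starting material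
5 | tert-butyl (3R)-3-methyl-5-(prop-1-en-2-yl)-3,6-dihydropyridine-1(2H)-carboxylate | C[C@H]1CN(C(=O)OC(C)(C)C)CC(C(C)=C)=C1 | intermediate
6 | B-alkyl-9-BBN adduct of 5 at C6 (C7 epimers) | C[C@H]1CN(C(=O)OC(C)(C)C)CC(C(C)CB2C3CCCC2CCC3)=C1 | intermediate
7 | bis-borane, 9-BBN on C6 and BH2 on C4a (boron trans to the C4 methyl and to C7; C7 epimers) | C[C@H]1CN(C(=O)OC(C)(C)C)C[C@@H](C(C)CB2C3CCCC2CCC3)[C@@H]1B | intermediate
8 | tert-butyl (3R,4R,5S)-4-hydroxy-3-(1-hydroxypropan-2-yl)-5-methylpiperidine-1-carboxylate (3,5-cis, 4-OH trans to both, C7 epimers) | C[C@H]1CN(C(=O)OC(C)(C)C)C[C@@H](C(C)CO)[C@@H]1O | intermediate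
9 | bicyclic lactol (C6 hemiacetal closed on the C4a oxygen; C6 and C7 epimers) | C[C@H]1CN(C(=O)OC(C)(C)C)C[C@H]2C(C)C(O)O[C@H]12 | intermediate
10 | tert-butyl 3,7-dimethyl-2-oxooctahydrofuro[3,2-c]pyridine-5-carboxylate, trans-fused (H-4a and H-7a trans), C7 epimers | C[C@H]1CN(C(=O)OC(C)(C)C)C[C@H]2C(C)C(=O)O[C@H]12 | intermediate
11 | the same trans-fused lactone, single epimer with the C7 methyl cis to H-7a | C[C@H]1CN(C(=O)OC(C)(C)C)C[C@H]2[C@H](C)C(=O)O[C@H]12 | intermediate
12 | tert-butyl (3R,4R,5S)-4-hydroxy-3-[(2S)-1-(methoxy(methyl)amino)-1-oxopropan-2-yl]-5-methylpiperidine-1-carboxylate | C[C@H]1CN(C(=O)OC(C)(C)C)C[C@@H]([C@H](C)C(=O)N(C)OC)[C@@H]1O | intermediate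
13 | tert-butyl (3R,5S)-3-[(2S)-1-(methoxy(methyl)amino)-1-oxopropan-2-yl]-5-methyl-4-oxopiperidine-1-carboxylate (3,5-cis) | C[C@H]1CN(C(=O)OC(C)(C)C)C[C@@H]([C@H](C)C(=O)N(C)OC)C1=O | intermediate
14 | tert-butyl (3R,5S)-3-methyl-4-methylidene-5-[(2S)-1-(methoxy(methyl)amino)-1-oxopropan-2-yl]piperidine-1-carboxylate | C=C1[C@@H](C)CN(C(=O)OC(C)(C)C)C[C@H]1[C@H](C)C(=O)N(C)OC | intermediate
15 | tert-butyl (3R,5S)-3-methyl-4-methylidene-5-[(2S)-1-oxopropan-2-yl]piperidine-1-carboxylate (3,5-cis) | C=C1[C@@H](C)CN(C(=O)OC(C)(C)C)C[C@H]1[C@H](C)C=O | intermediate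
16 | tert-butyl (4R,4aS,7S,7aR)-4,7-dimethyl-6-oxooctahydro-2H-cyclopenta[c]pyridine-2-carboxylate (cis-fused) | O=C1C[C@@H]2[C@@H](CN(C(=O)OC(C)(C)C)C[C@@H]2C)[C@@H]1C | intermediate
17 | tert-butyl (4R,4aS,6S,7S,7aR)-6-hydroxy-4,7-dimethyloctahydro-2H-cyclopenta[c]pyridine-2-carboxylate (present as its aluminium alkoxide) | O[C@H]1C[C@@H]2[C@@H](CN(C(=O)OC(C)(C)C)C[C@@H]2C)[C@@H]1C | intermediate
18 | (4R,4aS,6S,7S,7aR)-2,4,7-trimethyloctahydro-1H-cyclopenta[c]pyridin-6-ol | O[C@H]1C[C@@H]2[C@@H](CN(C)C[C@@H]2C)[C@@H]1C | intermediate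
19 | geranyl acetate | CC(C)=CCC/C(C)=C/COC(C)=O | starting material
20 | (2E,6E)-8-hydroxy-3,7-dimethylocta-2,6-dien-1-yl acetate | OC/C(C)=C/CC/C(C)=C/COC(C)=O | intermediate
21 | (2E,6E)-2,6-dimethylocta-2,6-diene-1,8-diol | OC/C(C)=C/CC/C(C)=C/CO | intermediate
22 | (2E,6E)-2,6-dimethylocta-2,6-dienedial | O=C/C(C)=C/CC/C(C)=C/C=O | intermediate
23 | (2E,6E)-2,6-dimethylocta-2,6-dienedioic acid | OC(=O)/C(C)=C/CC/C(C)=C/C(=O)O | intermediate
24 | monoester at C1 of the diacid (2-methyl-2-enoate end esterified, C8 acid free) | C/C(=C\C(=O)O)CC/C=C(\C)C(=O)O[C@@H]1C[C@@H]2[C@@H](CN(C)C[C@@H]2C)[C@@H]1C | intermediate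
25 | monoester at C8 of the diacid (3-methyl-2-enoate end esterified, C1 acid free) | C/C(=C\C(=O)O[C@@H]1C[C@@H]2[C@@H](CN(C)C[C@@H]2C)[C@@H]1C)CC/C=C(\C)C(=O)O | intermediate
26 | bis[(4R,4aS,6R,7S,7aR)-2,4,7-trimethyloctahydro-1H-cyclopenta[c]pyridin-6-yl] (2E,6E)-2,6-dimethylocta-2,6-dienedioate | C/C(=C\C(=O)O[C@@H]1C[C@@H]2[C@@H](CN(C)C[C@@H]2C)[C@@H]1C)CC/C=C(\C)C(=O)O[C@@H]1C[C@@H]2[C@@H](CN(C)C[C@@H]2C)[C@@H]1C | target

Total step count: 16. Longest linear sequence: 12 (steps 1 to 11 and step 16). Steps 12 to 15 form the side branch to the diacid.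

Steps most likely to fail

Step 10.
- What may go wrong: hydrogen may be delivered to the other face of the methylene, giving a trans ring fusion. Rhodium hydride may move the alkene into the ring. Decarbonylation may deactivate the catalyst.
- Fallback: it makes the same C5–C6 bond by stoichiometric, anionic chemistry, sets out from 14 and rejoins the route at 16.
- 9-BBN should add to the methylene of 14 from the equatorial direction, the face opposite to the two flanking substituents, to give the B-alkyl-9-BBN adduct F1.
- NaOH/H2O2 turns it into the all-cis primary alcohol F2.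
- Appel-type iodination (iodine, PPh3, imidazole) gives the primary iodide F3.
- Iodine–lithium exchange with t-BuLi in Et2O at −78 °C gives the primary alkyllithium F4, which closes onto the internal N-methoxy-N-methylamide and gives ketone 16 on work-up.

Step 3.
- What may go wrong: the small C4 methyl group may discriminate poorly between the two faces of the ring alkene. Material of the 3,5-trans series would then have to be removed, and it cannot be corrected later without risk to the enantiomeric purity.
- Fallback: it reverses the order in which the two ring substituents are introduced, so that the larger group stands next to C4a when the borane arrives. It sets out from 1 and rejoins the route at 8.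
- CuBr·SMe2 with a chiral ferrocenyl diphosphine catalyses the 1,4-addition of isopropenylmagnesium bromide to 1 and gives the bromomagnesium enolate F5.
- N-(5-chloropyridin-2-yl)bis(trifluoromethanesulfonimide) traps it as the enol triflate F6.
- Fe(acac)3-catalysed coupling with MeMgBr gives the skipped diene F7.
- 9-BBN takes the isopropenyl group and gives the B-alkyl-9-BBN adduct F8.
- BH3·THF then places hydrogen on C4 and boron on C4a anti to the bulky C7a substituent, which leads to 7 and, after oxidation, to 8.

Step 8.
- What may go wrong: the hindered ketone may react so slowly that the titanium methylidene starts to attack the amide carbonyl, or chelation by the N-methoxy amide may stall the reaction.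
- Fallback: C6 is carried as a silyl ether instead of an amide. It sets out from 11 and rejoins the route at 15.
- LiBH4 reduces lactone 11 to the C7-defined diol F9.
- TBSCl and imidazole silylate only the primary hydroxyl and give the silyl ether F10.
- Dess–Martin oxidation gives the cis ketone F11.
- With no second reactive carbonyl group left, Cp2TiMe2 can be used in excess and gives the methylidene silyl ether F12.
- TBAF frees the primary alcohol F13, and Dess–Martin oxidation gives 15.

Further compounds
F1 | step 10 | B-alkyl-9-BBN adduct of 14 at C5 (C5 cis to the C4 methyl and to C7) | C[C@H]1CN(C(=O)OC(C)(C)C)C[C@@H]([C@H](C)C(=O)N(C)OC)[C@H]1CB1C2CCCC1CCC2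
F2 | step 10 | all-cis tert-butyl 4-(hydroxymethyl)-3-[(2S)-1-(methoxy(methyl)amino)-1-oxopropan-2-yl]-5-methylpiperidine-1-carboxylate | C[C@H]1CN(C(=O)OC(C)(C)C)C[C@@H]([C@H](C)C(=O)N(C)OC)[C@H]1CO
F3 | step 10 | all-cis tert-butyl 4-(iodomethyl)-3-[(2S)-1-(methoxy(methyl)amino)-1-oxopropan-2-yl]-5-methylpiperidine-1-carboxylate | C[C@H]1CN(C(=O)OC(C)(C)C)C[C@@H]([C@H](C)C(=O)N(C)OC)[C@H]1CI
F4 | step 10 | primary alkyllithium from F3 (lithium on C5) | C[C@H]1CN(C(=O)OC(C)(C)C)C[C@@H]([C@H](C)C(=O)N(C)OC)[C@H]1C[Li]
F5 | step 3 | bromomagnesium enolate of tert-butyl (5R)-3-oxo-5-(prop-1-en-2-yl)piperidine-1-carboxylate (C4–O–MgBr, C4=C4a) | CC(=C)[C@@H]1CN(C(=O)OC(C)(C)C)CC(O[Mg]Br)=C1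
F6 | step 3 | tert-butyl (3R)-3-(prop-1-en-2-yl)-5-(trifluoromethylsulfonyloxy)-3,6-dihydropyridine-1(2H)-carboxylate | CC(=C)[C@@H]1CN(C(=O)OC(C)(C)C)CC(OS(=O)(=O)C(F)(F)F)=C1
F7 | step 3 | tert-butyl (3R)-5-methyl-3-(prop-1-en-2-yl)-3,6-dihydropyridine-1(2H)-carboxylate | CC(=C)[C@@H]1CN(C(=O)OC(C)(C)C)CC(C)=C1
F8 | step 3 | B-alkyl-9-BBN adduct of F7 at C6 (C7 epimers) | CC(CB1C2CCCC1CCC2)[C@@H]1CN(C(=O)OC(C)(C)C)CC(C)=C1
F9 | step 8 | tert-butyl (3R,4R,5S)-4-hydroxy-3-[(2S)-1-hydroxypropan-2-yl]-5-methylpiperidine-1-carboxylate | C[C@H]1CN(C(=O)OC(C)(C)C)C[C@@H]([C@H](C)CO)[C@@H]1O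
F10 | step 8 | primary tert-butyldimethylsilyl ether of F9 | C[C@H]1CN(C(=O)OC(C)(C)C)C[C@@H]([C@H](C)CO[Si](C)(C)C(C)(C)C)[C@@H]1O
F11 | step 8 | 3,5-cis 4-oxopiperidine from F10 | C[C@H]1CN(C(=O)OC(C)(C)C)C[C@@H]([C@H](C)CO[Si](C)(C)C(C)(C)C)C1=O
F12 | step 8 | 4-methylidene silyl ether from F11 | C=C1[C@@H](C)CN(C(=O)OC(C)(C)C)C[C@H]1[C@H](C)CO[Si](C)(C)C(C)(C)C
F13 | step 8 | tert-butyl (3R,5S)-5-[(2S)-1-hydroxypropan-2-yl]-3-methyl-4-methylidenepiperidine-1-carboxylate | C=C1[C@@H](C)CN(C(=O)OC(C)(C)C)C[C@H]1[C@H](C)CO
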